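**Retrosynthetic overview**
- Marchantin G ⇐ its tri-O-methyl ether (BBr3) ⇐ the macrocyclic carbinol (oxidation).
- Key disconnection: ring C and the 18-membered ring are opened together. Ring C comes from a 3-aryloxy-2-pyrone (four carbons) and an (E)-vinyl sulfone (two carbons) by intramolecular Diels–Alder, loss of CO2 and loss of sulfinic acid.
- The seco precursor comes from cross-metathesis with phenyl vinyl sulfone, aldehyde allylation, and a B-alkyl Suzuki coupling that makes the bibenzyl bridge.
- The two coupling partners come from SNAr of 3-hydroxy-2-pyrone on a 2-fluorobenzaldehyde followed by methylenation, and from a Chan–Lam diaryl ether synthesis.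
- Ring order: rings A, B and D are bought; the pyrone is carried as latent ring C; ring C and the macrocycle form last, in one operation.

Assumption: the target SMILES has no stereocentre and the macrocycle is conformationally mobile, so Marchantin G is achiral and needs no enantiocontrol; the one temporary carbinol centre is carried racemic and erased by oxidation. 3-Hydroxy-2H-pyran-2-one is taken as purchasable.

**Step 1**
Reactants: 1 3-hydroxy-2H-pyran-2-one; 2 2-fluoro-3-methoxybenzaldehyde
Product: 3 3-methoxy-2-[(2-oxo-2H-pyran-3-yl)oxy]benzaldehyde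
Conditions: K2CO3 (1.2 equiv), DMF, 80 °C
Reagents that add atoms: none
Why: Nucleophilic aromatic substitution (SNAr), in which the fluoride activated by the ortho formyl group is displaced through a Meisenheimer intermediate by the oxygen of the potassium pyran-3-olate, fixing the ring B–O–(future ring C) ether at the outset.

**Step 2**
Reactants: 3 3-methoxy-2-[(2-oxo-2H-pyran-3-yl)oxy]benzaldehyde
Product: 4 3-(2-ethenyl-6-methoxyphenoxy)-2H-pyran-2-one
Conditions: Ph3PCH3Br, KN(SiMe3)2, THF, −78 °C; ylide (1.05 equiv) added to 3, −78 to 0 °C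
Reagents that add atoms: methyltriphenylphosphonium bromide, C[P+](c1ccccc1)(c1ccccc1)c1ccccc1.[Br-]
Why: Wittig methylenation, in which the non-stabilised ylide consumes the aldehyde within minutes at −78 °C and inverse addition of one equivalent keeps it away from the less electrophilic pyrone lactone.

**Step 3**
Reactants: 5 4-bromophenylboronic acid; 6 3-hydroxy-4,5-dimethoxybenzaldehyde
Product: 7 3-(4-bromophenoxy)-4,5-dimethoxybenzaldehyde
Conditions: Cu(OAc)2 (20 mol %), pyridine, 4 Å molecular sieves, CH2Cl2, O2 (1 atm), rt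
Reagents that add atoms: none
Why: Chan–Lam oxidative C–O coupling arylates the phenol at room temperature and leaves untouched both the aryl bromide needed in step 4 and the aldehyde needed in step 5.

**Step 4**
Reactants: 4 3-(2-ethenyl-6-methoxyphenoxy)-2H-pyran-2-one; 7 3-(4-bromophenoxy)-4,5-dimethoxybenzaldehyde
Product: 9 4,5-dimethoxy-3-[4-(2-{3-methoxy-2-[(2-oxo-2H-pyran-3-yl)oxy]phenyl}ethyl)phenoxy]benzaldehyde, via alkyl-9-BBN adduct 8 (not isolated)
Conditions: 9-BBN (1.1 equiv), THF, 0 °C to rt; then 7, PdCl2(dppf) (5 mol %), K3PO4 (3 M aq.), DMF, rt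
Reagents that add atoms: none
Why: Anti-Markovnikov hydroboration of the styrene followed by B-alkyl Suzuki–Miyaura coupling with the aryl bromide gives the saturated bibenzyl bridge directly at room temperature, tolerating the aldehyde and avoiding a hydrogenation that would threaten the pyrone.

**Step 5**
Reactants: 9 4,5-dimethoxy-3-[4-(2-{3-methoxy-2-[(2-oxo-2H-pyran-3-yl)oxy]phenyl}ethyl)phenoxy]benzaldehyde
Product: 10 racemic 3-{2-[2-(4-{5-(1-hydroxybut-3-en-1-yl)-2,3-dimethoxyphenoxy}phenyl)ethyl]-6-methoxyphenoxy}-2H-pyran-2-one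
Conditions: allylB(pin) (1.5 equiv), Sc(OTf)3 (5 mol %), CH2Cl2, −40 °C to rt; aq. NaHCO3 work-up
Reagents that add atoms: allylboronic acid pinacol ester, C=CCB1OC(C)(C)C(C)(C)O1
Why: Lewis acid-catalysed allylboration of the aldehyde through a closed six-membered transition state is chemoselective over the pyrone lactone, and the new carbinol centre is made racemic on purpose because step 8 oxidises it away.

**Step 6**
Reactants: 10 racemic 3-{2-[2-(4-{5-(1-hydroxybut-3-en-1-yl)-2,3-dimethoxyphenoxy}phenyl)ethyl]-6-methoxyphenoxy}-2H-pyran-2-one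
Product: 11 racemic 3-{2-[2-(4-{5-[(3E)-1-hydroxy-4-(phenylsulfonyl)but-3-en-1-yl]-2,3-dimethoxyphenoxy}phenyl)ethyl]-6-methoxyphenoxy}-2H-pyran-2-one
Conditions: phenyl vinyl sulfone (3 equiv), second-generation Hoveyda–Grubbs catalyst RuCl2(H2IMes)(=CH-C6H4-2-OiPr) (5 mol %), CH2Cl2, 40 °C
Reagents that add atoms: phenyl vinyl sulfone, C=CS(=O)(=O)c1ccccc1
Why: Olefin cross-metathesis of the terminal alkene with the electron-poor partner phenyl vinyl sulfone gives the (E)-vinyl sulfone under thermodynamic control, while the endocyclic conjugated pyrone double bonds are inert to the ruthenium carbene.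

**Step 7**
Reactants: 11 racemic 3-{2-[2-(4-{5-[(3E)-1-hydroxy-4-(phenylsulfonyl)but-3-en-1-yl]-2,3-dimethoxyphenoxy}phenyl)ethyl]-6-methoxyphenoxy}-2H-pyran-2-one
Product: 14 macrocyclic carbinol (Marchantin G tri-O-methyl ether in which the ketone is a racemic CH(OH)), via bridged lactone cycloadduct 12 (not isolated), via cyclohexadienyl sulfone 13 (not isolated)
Conditions: 2,6-di-tert-butyl-4-methylpyridine (2 equiv), BHT (10 mol %), o-dichlorobenzene (0.001 M), 180 °C, 48 h
Reagents that add atoms: none
Why: Proposed new method: the electron-rich 3-aryloxy-2-pyrone (largest HOMO coefficient at C6) adds across the electron-poor (E)-vinyl sulfone (largest LUMO coefficient at the alkyl-bearing β-carbon) so that C6 bonds to the β-carbon and C3 to the sulfonyl carbon, closing the six-membered carbocycle and the 18-membered ring together, after which cycloreversion expels CO2 and aromatisation-driven loss of benzenesulfinic acid (scavenged by the hindered pyridine) leaves the side chain meta to the aryloxy group as in ring C, with no stereocentre set; the closest known reaction type is the intramolecular α-pyrone/vinyl sulfone Diels–Alder–decarboxylation–sulfinate elimination used to build an arene inside a strained bis(bibenzyl) cyclophane, extended here to an entropically harder 18-membered closure under high dilution.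

**Step 8**
Reactants: 14 macrocyclic carbinol (Marchantin G tri-O-methyl ether in which the ketone is a racemic CH(OH))
Product: 15 Marchantin G tri-O-methyl ether
Conditions: Dess–Martin periodinane (1.3 equiv), CH2Cl2, 0 °C to rt
Reagents that add atoms: none
Why: Dess–Martin oxidation converts the benzylic secondary alcohol into the deoxybenzoin ketone under neutral conditions without touching the aryl ethers, and removes the only stereocentre.

**Step 9**
Reactants: 15 Marchantin G tri-O-methyl ether
Product: 16 Marchantin G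
Conditions: BBr3 (6 equiv), CH2Cl2, −78 °C to rt; then H2O
Reagents that add atoms: none
Why: Lewis acid-mediated aryl methyl ether cleavage (BBr3 complexation, then bromide attack at methyl) frees the three phenols while the diaryl ethers and the ketone survive, giving achiral Marchantin G.

**Compound list**
1 | 3-hydroxy-2H-pyran-2-one | OC1=CC=COC1=O | starting material
2 | 2-fluoro-3-methoxybenzaldehyde | COc1cccc(C=O)c1F | starting material
3 | 3-methoxy-2-[(2-oxo-2H-pyran-3-yl)oxy]benzaldehyde | COc1cccc(C=O)c1OC1=CC=COC1=O | intermediate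
4 | 3-(2-ethenyl-6-methoxyphenoxy)-2H-pyran-2-one | COc1cccc(C=C)c1OC1=CC=COC1=O | intermediate
5 | 4-bromophenylboronic acid | OB(O)c1ccc(Br)cc1 | starting material
6 | 3-hydroxy-4,5-dimethoxybenzaldehyde | COc1cc(C=O)cc(O)c1OC | starting material
7 | 3-(4-bromophenoxy)-4,5-dimethoxybenzaldehyde | COc1cc(C=O)cc(Oc2ccc(Br)cc2)c1OC | intermediate
8 | 3-{2-[2-(9-borabicyclo[3.3.1]nonan-9-yl)ethyl]-6-methoxyphenoxy}-2H-pyran-2-one (alkyl-9-BBN adduct, not isolated) | COc1cccc(CCB2C3CCCC2CCC3)c1OC1=CC=COC1=O | intermediate
9 | 4,5-dimethoxy-3-[4-(2-{3-methoxy-2-[(2-oxo-2H-pyran-3-yl)oxy]phenyl}ethyl)phenoxy]benzaldehyde | COc1cccc(CCc2ccc(Oc3cc(C=O)cc(OC)c3OC)cc2)c1OC1=CC=COC1=O | intermediate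
10 | racemic 3-{2-[2-(4-{5-(1-hydroxybut-3-en-1-yl)-2,3-dimethoxyphenoxy}phenyl)ethyl]-6-methoxyphenoxy}-2H-pyran-2-one | C=CCC(O)c1cc(OC)c(OC)c(Oc2ccc(CCc3cccc(OC)c3OC3=CC=COC3=O)cc2)c1 | intermediate
11 | racemic 3-{2-[2-(4-{5-[(3E)-1-hydroxy-4-(phenylsulfonyl)but-3-en-1-yl]-2,3-dimethoxyphenoxy}phenyl)ethyl]-6-methoxyphenoxy}-2H-pyran-2-one | O=S(=O)(/C=C/CC(O)c1cc(OC)c(OC)c(Oc2ccc(CCc3cccc(OC)c3OC3=CC=COC3=O)cc2)c1)c1ccccc1 | intermediate
12 | bridged lactone cycloadduct: 2-oxabicyclo[2.2.2]oct-5-en-3-one spanned by the macrocycle, aryloxy at the bridgehead next to C=O, PhSO2 and the CH2CH(OH)Ar chain on the ethano bridge (diastereomer mixture, not isolated) | O=C1OC2C=CC13Oc4c(OC)cccc4CCc4ccc(cc4)Oc4cc(cc(OC)c4OC)C(O)CC2C3S(=O)(=O)c1ccccc1 | intermediate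
13 | cyclohexadienyl sulfone: macrocycle in which the future ring C is a 1-aryloxy-6-(phenylsulfonyl)cyclohexa-1,3-diene carrying the CH2CH(OH)Ar chain at C5 (diastereomer mixture, not isolated) | O=S(=O)(c1ccccc1)C1C2CC(O)c3cc(OC)c(OC)c(c3)Oc3ccc(cc3)CCc3cccc(OC)c3OC1=CC=C2 | intermediate
14 | macrocyclic carbinol: Marchantin G tri-O-methyl ether with CH(OH) in place of C=O (racemic) | OC1Cc2cccc(c2)Oc2c(OC)cccc2CCc2ccc(cc2)Oc2cc1cc(OC)c2OC | intermediate
15 | Marchantin G tri-O-methyl ether | O=C1Cc2cccc(c2)Oc2c(OC)cccc2CCc2ccc(cc2)Oc2cc1cc(OC)c2OC | intermediate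
16 | Marchantin G | O=C1Cc2cccc(c2)Oc2c(O)cccc2CCc2ccc(cc2)Oc2cc1cc(O)c2O | target

**Step count and risks**
Total step count: 9. Longest linear sequence: 8 steps (steps 1, 2, 4, 5, 6, 7, 8, 9); step 3 is a one-step side branch.

Most likely to fail, first: step 7. The 18-membered closure has a low effective molarity, the diene/dienophile pair is only moderately activated, and the vinyl sulfone can isomerise to the unreactive allyl sulfone before it reacts. The fallback makes ring C and the macrocycle in two separate operations; it sets out from 7 and 4 and comes back to the route at 14. Aldehyde 7 is allylated with allylB(pin)/Sc(OTf)3 to 1-[3-(4-bromophenoxy)-4,5-dimethoxyphenyl]but-3-en-1-ol F1. Cross-metathesis with phenyl vinyl sulfone gives (3E)-1-[3-(4-bromophenoxy)-4,5-dimethoxyphenyl]-4-(phenylsulfonyl)but-3-en-1-ol F2. An intermolecular Diels–Alder/CO2 loss/sulfinate loss between F2 and pyrone styrene 4 at 1 M and 150 °C, where no ring-closing entropy is paid, gives the open-chain ring C compound 1-[3-(4-bromophenoxy)-4,5-dimethoxyphenyl]-2-[3-(2-ethenyl-6-methoxyphenoxy)phenyl]ethanol F3. Hydroboration of its styrene with 9-BBN and an intramolecular B-alkyl Suzuki coupling under high dilution (PdCl2(dppf), K3PO4, THF/DMF/H2O) then closes the 18-membered ring at the bibenzyl bond to give 14.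

Second: step 1. The pyran-3-olate is a weak and ambident nucleophile, and the fluoride is flanked by two ortho substituents. The fallback replaces SNAr by copper catalysis; it sets out from 1 and comes back at 3. Compound 1 is coupled with 2-bromo-3-methoxybenzaldehyde under Ullmann ether conditions (CuI, picolinic acid, K3PO4, DMSO, 80 °C), with the ortho formyl group assisting oxidative addition; no new compound arises on the way, F0.

Third: step 4. The pyrone must survive 9-BBN and aqueous phosphate. The fallback builds the bibenzyl by olefination/hydrogenation and forms the diaryl ether last; it sets out from 3 and comes back at 9. Wittig reaction of 3 with (4-bromobenzyl)triphenylphosphonium bromide (K2CO3, 18-crown-6, CH2Cl2) gives the stilbene 3-{2-[2-(4-bromophenyl)ethenyl]-6-methoxyphenoxy}-2H-pyran-2-one F4 as an E/Z mixture. Homogeneous hydrogenation with RhCl(PPh3)3/H2 reduces only the disubstituted alkene to 3-{2-[2-(4-bromophenyl)ethyl]-6-methoxyphenoxy}-2H-pyran-2-one F5. Palladium-catalysed C–O coupling of F5 with phenol 6 (Pd(OAc)2, tBuXPhos, K3PO4, toluene, 90 °C) gives 9.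

**Further compounds**
F1 | step 7 | 1-[3-(4-bromophenoxy)-4,5-dimethoxyphenyl]but-3-en-1-ol | C=CCC(O)c1cc(OC)c(OC)c(Oc2ccc(Br)cc2)c1
F2 | step 7 | (3E)-1-[3-(4-bromophenoxy)-4,5-dimethoxyphenyl]-4-(phenylsulfonyl)but-3-en-1-ol | O=S(=O)(/C=C/CC(O)c1cc(OC)c(OC)c(Oc2ccc(Br)cc2)c1)c1ccccc1
F3 | step 7 | 1-[3-(4-bromophenoxy)-4,5-dimethoxyphenyl]-2-[3-(2-ethenyl-6-methoxyphenoxy)phenyl]ethanol | C=Cc1cccc(OC)c1Oc1cccc(CC(O)c2cc(OC)c(OC)c(Oc3ccc(Br)cc3)c2)c1
F0 | step 1 | none | none
F4 | step 4 | 3-{2-[2-(4-bromophenyl)ethenyl]-6-methoxyphenoxy}-2H-pyran-2-one (E/Z mixture) | COc1cccc(C=Cc2ccc(Br)cc2)c1OC1=CC=COC1=O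
F5 | step 4 | 3-{2-[2-(4-bromophenyl)ethyl]-6-methoxyphenoxy}-2H-pyran-2-one | COc1cccc(CCc2ccc(Br)cc2)c1OC1=CC=COC1=O
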